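**Plan**

- Retrosynthesis: both acetate C–O bonds are cut last (C2–OAc goes back to a C2 ketone). The ketone is cut at C10–C9 (ring B), and in the same operation ring A is contracted by taking C1 out from between C2 and C10. This gives a 1-hydroxybicyclo[3.1.0]hexane (cyclopentane C2–C3–C4–C5–C10 with C1 as the cyclopropane CH2) that carries the whole C6–C15 chain with a phenylsulfonyl group on C7. The last cut is C6–C7.
- Enabling feature: in ring A the C2 carbonyl is β to the quaternary C10 through C1H2, so C2(=O)–C1–C10 is a 3-oxocyclohexyl unit. Alkoxy-radical scission of the C2–C10 bond of a fused cyclopropanol gives exactly this unit as a tertiary C10 radical. C9 lies 6-endo to C10 along C5–C6–C7–C8=C9, and a sulfonyl group on C7 turns the resulting C8 radical into the 7,8-double bond.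
- Forward: a cyclopentenone bromide (three steps) and a geranyl-acetate-derived allyl sulfone (three steps) are joined at C6–C7. C5 is set, C20 is added, the ketone is enol-silylated and cyclopropanated. One step then makes ring A (five to six atoms) and ring B. Reduction and acetylation finish.
- Stereochemistry: C5 comes from a ligand-controlled copper hydride conjugate reduction. C10 and C9 follow from C5 through a chair 6-endo transition state and the E C8=C9 alkene. C2 comes from hydride attack on the face away from the axial methyls on C4 and C10. The 13E alkene is carried from geranyl acetate.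

Key step: step 11

Remark on numbering: C1–C20 are the labdane numbers of the target and are used for the corresponding atoms of all intermediates.

Assumption: (R)-p-tol-BINAP is taken to direct hydride to the enone face that gives the C5 configuration drawn, by analogy with simple 3-alkylcyclopent-2-enones; if the sense proves opposite, (S)-p-tol-BINAP is used.

**Route**

Step 1
Reactants: 1 3-ethoxycyclopent-2-en-1-one
Product: 3 3-ethoxy-5,5-dimethylcyclopent-2-en-1-one, via 3-ethoxy-5-methylcyclopent-2-en-1-one 2 (not isolated)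
Conditions: LiN(i-Pr)2 (LDA), THF, −78 °C, then MeI; repeated once in the same flask (LDA, then MeI, −78 °C → rt)
Reagents that add atoms: iodomethane CI
Why: Stork–Danheiser alkylation, in which the vinylogous ester is deprotonated kinetically only at the α′ carbon, so two successive methylations build the gem-dimethyl carbon (future C4) next to the carbonyl.

Step 2
Reactants: 3 3-ethoxy-5,5-dimethylcyclopent-2-en-1-one
Product: 5 3,4,4-trimethylcyclopent-2-en-1-one, via tertiary allylic alcohol 4 (not isolated)
Conditions: MeLi, Et2O, −78 → 0 °C; then 1 M HCl, rt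
Reagents that add atoms: methyllithium [Li]C
Why: Stork–Danheiser carbonyl transposition, in which 1,2-addition followed by acidic enol ether hydrolysis and dehydration places the new methyl (future C6) on the β-carbon (future C5) beside the gem-dimethyl carbon and turns the former enol ether carbon into the ketone (future C2).

Step 3
Reactants: 5 3,4,4-trimethylcyclopent-2-en-1-one
Product: 6 3-(bromomethyl)-4,4-dimethylcyclopent-2-en-1-one
Conditions: NBS, AIBN (cat.), PhCF3, 80 °C
Reagents that add atoms: N-bromosuccinimide O=C1CCC(=O)N1Br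
Why: Wohl–Ziegler bromination of the γ-methyl group, the only position that gives a radical conjugated with the enone because the ring γ-carbon is quaternary, as is known for 3-methylcycloalk-2-enones.

Step 4
Reactants: 7 geranyl acetate
Product: 8 (2E,6E)-8-hydroxy-3,7-dimethylocta-2,6-dien-1-yl acetate
Conditions: SeO2 (cat.), t-BuOOH, salicylic acid (cat.), CH2Cl2, rt
Reagents that add atoms: selenium dioxide O=[Se]=O (re-formed by tert-butyl hydroperoxide CC(C)(C)OO)
Why: Riley allylic oxidation, which attacks the more electron-rich distal alkene and, through the ene/[2,3] sequence, hydroxylates only its E-methyl group, a known reaction of geranyl acetate.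

Step 5
Reactants: 8 (2E,6E)-8-hydroxy-3,7-dimethylocta-2,6-dien-1-yl acetate
Product: 9 (2E,6E)-8-bromo-3,7-dimethylocta-2,6-dien-1-yl acetate
Conditions: CBr4, PPh3, CH2Cl2, −20 → 0 °C
Reagents that add atoms: tetrabromomethane BrC(Br)(Br)Br
Why: Appel reaction of a primary allylic alcohol, which proceeds by direct displacement at low temperature and keeps the position and E geometry of the alkene.

Step 6
Reactants: 9 (2E,6E)-8-bromo-3,7-dimethylocta-2,6-dien-1-yl acetate
Product: 10 (2E,6E)-3,7-dimethyl-8-(phenylsulfonyl)octa-2,6-dien-1-yl acetate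
Conditions: PhSO2Na, DMF, rt
Reagents that add atoms: sodium benzenesulfinate [Na+].[O-]S(=O)c1ccccc1
Why: S-alkylation of the sulfinate by the primary allylic bromide gives the allyl sulfone whose CH2 becomes C7, the carbanion site for step 7 and the radical leaving-group site for step 11.

Step 7
Reactants: 10 (2E,6E)-3,7-dimethyl-8-(phenylsulfonyl)octa-2,6-dien-1-yl acetate and 6 3-(bromomethyl)-4,4-dimethylcyclopent-2-en-1-one
Product: 11 (2E,6E)-9-(5,5-dimethyl-3-oxocyclopent-1-en-1-yl)-3,7-dimethyl-8-(phenylsulfonyl)nona-2,6-dien-1-yl acetate (both epimers at the sulfone carbon)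
Conditions: LiN(SiMe3)2 (LiHMDS), THF, −78 °C; then 6, −78 → −40 °C
Reagents that add atoms: none
Why: Alkylation of the allyl sulfone carbanion at its α-carbon forms C6–C7 by displacement on the vinylogous α-bromo ketone; conjugate addition is shut off because the β-carbon of 6 is fully substituted, and LiHMDS is too weak a base to enolise the acetate.

Step 8
Reactants: 11 (2E,6E)-9-(5,5-dimethyl-3-oxocyclopent-1-en-1-yl)-3,7-dimethyl-8-(phenylsulfonyl)nona-2,6-dien-1-yl acetate
Product: 13 (2E,6E)-3,7-dimethyl-8-(phenylsulfonyl)-9-[(1S,2S)-2,5,5-trimethyl-3-oxocyclopentyl]nona-2,6-dien-1-yl acetate, via silyl enol ether 12 (not isolated)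
Conditions: CuCl (5 mol%), NaOt-Bu (5 mol%), (R)-p-tol-BINAP (5 mol%), (EtO)2MeSiH, toluene, 0 °C → rt; then Bu4N[Ph3SiF2] (TBAT), MeI, CH2Cl2, rt
Reagents that add atoms: iodomethane CI; diethoxymethylsilane CCO[SiH](C)OCC (its silicon stays only in 12)
Why: Asymmetric copper hydride conjugate reduction of a 3-substituted cyclopent-2-enone sets C5 by ligand-controlled hydride delivery to one enone face, and fluoride-promoted C-methylation of the regiodefined enol silane adds C20 at C10 trans to the side chain (this centre is erased in step 9).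

Step 9
Reactants: 13 (2E,6E)-3,7-dimethyl-8-(phenylsulfonyl)-9-[(1S,2S)-2,5,5-trimethyl-3-oxocyclopentyl]nona-2,6-dien-1-yl acetate
Product: 14 (2E,6E)-3,7-dimethyl-8-(phenylsulfonyl)-9-{(1R)-2,5,5-trimethyl-3-[(trimethylsilyl)oxy]cyclopent-2-en-1-yl}nona-2,6-dien-1-yl acetate
Conditions: TMSCl, NaI, Et3N, MeCN, rt
Reagents that add atoms: chlorotrimethylsilane C[Si](C)(C)Cl
Why: Enol silylation under equilibrating conditions (iodotrimethylsilane formed in the flask) should give the more substituted enol ether across C2=C10, as is general for 2-methylcycloalkanones.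

Step 10
Reactants: 14 (2E,6E)-3,7-dimethyl-8-(phenylsulfonyl)-9-{(1R)-2,5,5-trimethyl-3-[(trimethylsilyl)oxy]cyclopent-2-en-1-yl}nona-2,6-dien-1-yl acetate
Product: 16 (2E,6E)-9-[(1S,2R,5S)-5-hydroxy-1,3,3-trimethylbicyclo[3.1.0]hexan-2-yl]-3,7-dimethyl-8-(phenylsulfonyl)nona-2,6-dien-1-yl acetate, via trimethylsilyl cyclopropyl ether 15 (not isolated)
Conditions: Et2Zn, CH2I2, CH2Cl2, 0 °C → rt; then PPTS (cat.), MeOH, 0 °C
Reagents that add atoms: diiodomethane ICI
Why: Simmons–Smith cyclopropanation should pick the electron-rich silyl enol ether over the two side-chain alkenes, which are deactivated by their allylic sulfonyl and acetoxy groups, and add C1 anti to the C5 substituent (both new centres are destroyed in step 11); mild acidic methanolysis then frees the cyclopropanol without touching the acetate.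

Step 11
Reactants: 16 (2E,6E)-9-[(1S,2R,5S)-5-hydroxy-1,3,3-trimethylbicyclo[3.1.0]hexan-2-yl]-3,7-dimethyl-8-(phenylsulfonyl)nona-2,6-dien-1-yl acetate
Product: 17 (5R,9R,10R)-2-oxolabda-7,13E-dien-15-yl acetate
Conditions: Mn(acac)3 (20 mol%), 2,6-lutidine, degassed MeCN/t-BuOH (0.01 M), 40 °C
Reagents that add atoms: none
Why: Proposed new method: ligand exchange at Mn(acac)3 gives a trivalent manganese cyclopropanolate that collapses with scission of the strained C2–C10 bond (the bond shared by the two rings), which expands the cyclopentane by C1 into ring A and leaves a tertiary 3-oxocyclohexyl radical at C10; this radical adds to C9 of the allyl sulfone, the β-sulfonyl C8 radical expels PhSO2•, and divalent manganese reduces PhSO2• to sulfinate, so the step is a redox-neutral isomerisation with loss of benzenesulfinic acid. The closest known reaction types are the manganese- or iron-mediated oxidative ring expansion–cyclisation of 1-hydroxy- and 1-siloxybicyclo[n.1.0]alkanes that carry a tethered alkene, the radical allylation of ring-opened cycloalkanols with allyl sulfones, and, for the ring-B closure itself, radical polyene cyclisations that pass through tertiary cyclohexyl radicals. Ring A arises by one-carbon ring expansion (five to six ring atoms) and ring B by 6-endo-trig radical closure. C10 and C9 are both controlled by C5: in the chair transition state the C5 tether is equatorial on ring A, so the new C10–C9 bond forms equatorial (trans ring fusion with axial C20), and the E geometry of C8=C9 places C11 equatorial on ring B. The step needs internal rather than external cyclopropane cleavage (the tertiary radical is favoured and external cleavage is reversible by 3-exo reclosure on the carbonyl), 6-endo rather than 5-exo attack (5-exo would join two fully substituted carbons), and fragmentation before the C8 radical can attack C13=C14, which the sulfonyl group on C7 secures for both C7 epimers, while a solvent without weak C–H bonds and high dilution keep the C10 radical alive until it cyclises.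

Step 12
Reactants: 17 (5R,9R,10R)-2-oxolabda-7,13E-dien-15-yl acetate
Product: 18 (2S,5R,9R,10R)-2-hydroxylabda-7,13E-dien-15-yl acetate
Conditions: NaBH4, MeOH/CH2Cl2, −20 °C
Reagents that add atoms: none
Why: Ketone reduction in which the two syn-axial methyl groups on C4 and C10 block the axial trajectory, so hydride should enter equatorially and give the axial (2S) alcohol cis to the C10 methyl; the acetate survives borohydride at low temperature.

Step 13
Reactants: 18 (2S,5R,9R,10R)-2-hydroxylabda-7,13E-dien-15-yl acetate
Product: 19 (2S,5R,9R,10R)-labda-7,13E-diene-2,15-diyl diacetate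
Conditions: Ac2O, pyridine, DMAP (cat.), CH2Cl2, rt → 40 °C
Reagents that add atoms: acetic anhydride CC(=O)OC(C)=O
Why: DMAP-catalysed acylation of the hindered axial secondary alcohol completes the diacetate without affecting any stereocentre or alkene.

**Compound list**

1 | 3-ethoxycyclopent-2-en-1-one | CCOC1=CC(=O)CC1 | starting material
2 | 3-ethoxy-5-methylcyclopent-2-en-1-one (racemic, not isolated) | CCOC1=CC(=O)C(C)C1 | intermediate
3 | 3-ethoxy-5,5-dimethylcyclopent-2-en-1-one | CCOC1=CC(=O)C(C)(C)C1 | intermediate
4 | 3-ethoxy-1,5,5-trimethylcyclopent-2-en-1-ol (racemic, not isolated) | CCOC1=CC(C)(O)C(C)(C)C1 | intermediate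
5 | 3,4,4-trimethylcyclopent-2-en-1-one | CC1=CC(=O)CC1(C)C | intermediate
6 | 3-(bromomethyl)-4,4-dimethylcyclopent-2-en-1-one | BrCC1=CC(=O)CC1(C)C | intermediate
7 | geranyl acetate, (2E)-3,7-dimethylocta-2,6-dien-1-yl acetate | CC(=O)OC/C=C(\C)CCC=C(C)C | starting material
8 | (2E,6E)-8-hydroxy-3,7-dimethylocta-2,6-dien-1-yl acetate | CC(=O)OC/C=C(\C)CC/C=C(\C)CO | intermediate
9 | (2E,6E)-8-bromo-3,7-dimethylocta-2,6-dien-1-yl acetate | CC(=O)OC/C=C(\C)CC/C=C(\C)CBr | intermediate
10 | (2E,6E)-3,7-dimethyl-8-(phenylsulfonyl)octa-2,6-dien-1-yl acetate | CC(=O)OC/C=C(\C)CC/C=C(\C)CS(=O)(=O)c1ccccc1 | intermediate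
11 | (2E,6E)-9-(5,5-dimethyl-3-oxocyclopent-1-en-1-yl)-3,7-dimethyl-8-(phenylsulfonyl)nona-2,6-dien-1-yl acetate (both epimers at the sulfone carbon C7) | CC(=O)OC/C=C(\C)CC/C=C(\C)C(CC1=CC(=O)CC1(C)C)S(=O)(=O)c1ccccc1 | intermediate
12 | (2E,6E)-9-[(1S)-3-{[diethoxy(methyl)silyl]oxy}-5,5-dimethylcyclopent-2-en-1-yl]-3,7-dimethyl-8-(phenylsulfonyl)nona-2,6-dien-1-yl acetate (C7 epimers, not isolated) | CC(=O)OC/C=C(\C)CC/C=C(\C)C(S(=O)(=O)c1ccccc1)C[C@@H]1C(C)(C)CC(O[Si](C)(OCC)OCC)=C1 | intermediate
13 | (2E,6E)-3,7-dimethyl-8-(phenylsulfonyl)-9-[(1S,2S)-2,5,5-trimethyl-3-oxocyclopentyl]nona-2,6-dien-1-yl acetate (ring substituents trans; C7 epimers) | CC(=O)OC/C=C(\C)CC/C=C(\C)C(S(=O)(=O)c1ccccc1)C[C@@H]1C(C)(C)CC(=O)[C@H]1C | intermediate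
14 | (2E,6E)-3,7-dimethyl-8-(phenylsulfonyl)-9-{(1R)-2,5,5-trimethyl-3-[(trimethylsilyl)oxy]cyclopent-2-en-1-yl}nona-2,6-dien-1-yl acetate (C7 epimers) | CC(=O)OC/C=C(\C)CC/C=C(\C)C(S(=O)(=O)c1ccccc1)C[C@@H]1C(C)(C)CC(O[Si](C)(C)C)=C1C | intermediate
15 | (2E,6E)-3,7-dimethyl-8-(phenylsulfonyl)-9-{(1S,2R,5S)-1,3,3-trimethyl-5-[(trimethylsilyl)oxy]bicyclo[3.1.0]hexan-2-yl}nona-2,6-dien-1-yl acetate (cyclopropane CH2 anti to the side chain; C7 epimers, not isolated) | CC(=O)OC/C=C(\C)CC/C=C(\C)C(S(=O)(=O)c1ccccc1)C[C@@H]1C(C)(C)C[C@@]2(O[Si](C)(C)C)C[C@@]12C | intermediate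
16 | (2E,6E)-9-[(1S,2R,5S)-5-hydroxy-1,3,3-trimethylbicyclo[3.1.0]hexan-2-yl]-3,7-dimethyl-8-(phenylsulfonyl)nona-2,6-dien-1-yl acetate (cyclopropane CH2 anti to the side chain; C7 epimers) | CC(=O)OC/C=C(\C)CC/C=C(\C)C(S(=O)(=O)c1ccccc1)C[C@@H]1C(C)(C)C[C@@]2(O)C[C@@]12C | intermediate
17 | (5R,9R,10R)-2-oxolabda-7,13E-dien-15-yl acetate, i.e. (2E)-3-methyl-5-[(1R,4aR,8aR)-2,5,5,8a-tetramethyl-7-oxo-1,4,4a,5,6,7,8,8a-octahydronaphthalen-1-yl]pent-2-en-1-yl acetate | CC(=O)OC/C=C(\C)CC[C@@H]1C(C)=CC[C@@H]2C(C)(C)CC(=O)C[C@@]12C | intermediate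
18 | (2S,5R,9R,10R)-2-hydroxylabda-7,13E-dien-15-yl acetate (axial 2-OH, cis to the C10 methyl) | CC(=O)OC/C=C(\C)CC[C@@H]1C(C)=CC[C@@H]2C(C)(C)C[C@H](O)C[C@@]12C | intermediate
19 | (2S,5R,9R,10R)-labda-7,13E-diene-2,15-diyl diacetate (trans-decalin, axial 2-acetoxy cis to the C10 methyl, equatorial C9 side chain) | CC(=O)OC/C=C(\C)CC[C@@H]1C(C)=CC[C@@H]2C(C)(C)C[C@H](OC(C)=O)C[C@@]12C | target

**Step count and risks**

Total steps: 13. Longest linear sequence: 10 (steps 4–13; the ring branch, steps 1–3 then 7–13, is equally long).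

Steps most likely to fail:

1. Step 11 (Proposed new method). The tertiary C10 radical may be reduced or oxidised before it closes ring B, the closure may leak to the cis-fused ring system, and sulfonyl radicals may add reversibly to the side-chain alkene and scramble its geometry if manganese turnover is slow. The fallback separates ring expansion from ring closure and uses known reaction types. It sets out from cyclopropanol 16. FeCl3 (2.2 equiv) in DMF at 0 °C should perform the established oxidative ring expansion of fused cyclopropanols with chlorine transfer to the tertiary radical, giving the β-chloro ketone (2E,6E)-9-[(1R)-2-chloro-2,6,6-trimethyl-4-oxocyclohexyl]-3,7-dimethyl-8-(phenylsulfonyl)nona-2,6-dien-1-yl acetate F1. Hexabutylditin, (Bu3Sn)2, under irradiation in refluxing benzene then regenerates the same C10 radical from the tertiary chloride with no oxidant or hydrogen donor present. The usual tin-mediated addition–fragmentation chain onto the allyl sulfone should close ring B with loss of the sulfonyl group, and the route is rejoined at ketone 17.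

2. Step 8. Hydride delivery to a β-carbon flanked by a quaternary carbon may be slow or poorly face-selective. During the fluoride-promoted methylation, a proton may also pass from the acidic sulfone-bearing C7 to the enolate, so that C7 is methylated. The fallback sets out from enone 11, which is reduced as in step 8 to enol silane 12. Instead of fluoride and MeI, 12 is cyclopropanated (Et2Zn, CH2I2) to the siloxycyclopropane (2E,6E)-9-[(1S,2S,5S)-5-{[diethoxy(methyl)silyl]oxy}-3,3-dimethylbicyclo[3.1.0]hexan-2-yl]-3,7-dimethyl-8-(phenylsulfonyl)nona-2,6-dien-1-yl acetate F2. Acid-catalysed methanolysis (HCl cat., MeOH) cleaves the external cyclopropane bond, so C20 arrives as a CH2 plus a proton and no enolate is formed. The route is rejoined at ketone 13.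

3. Step 10. The zinc carbenoid may also cyclopropanate the side-chain alkenes, methylene transfer to the tetrasubstituted enol ether may be sluggish, and the cyclopropanol may ring-open during desilylation. The fallback sets out from silyl enol ether 14. A Mukaiyama aldol reaction with aqueous formaldehyde (Yb(OTf)3 cat., THF/H2O) should give (2E,6E)-9-[(1R)-2-(hydroxymethyl)-2,5,5-trimethyl-3-oxocyclopentyl]-3,7-dimethyl-8-(phenylsulfonyl)nona-2,6-dien-1-yl acetate F3. I2, PPh3 and imidazole in toluene at 80 °C convert it to (2E,6E)-9-[(1R)-2-(iodomethyl)-2,5,5-trimethyl-3-oxocyclopentyl]-3,7-dimethyl-8-(phenylsulfonyl)nona-2,6-dien-1-yl acetate F4. SmI2 in THF (−78 → 0 °C) then closes the three-membered ring by ketyl–halide coupling. The route is rejoined at cyclopropanol 16, obtained together with its ring-fusion diastereomer, which enters step 11 equally.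

**Further compounds**

F1 | step 11 | (2E,6E)-9-[(1R)-2-chloro-2,6,6-trimethyl-4-oxocyclohexyl]-3,7-dimethyl-8-(phenylsulfonyl)nona-2,6-dien-1-yl acetate (mixture at the chlorine-bearing carbon and at C7) | CC(=O)OC/C=C(\C)CC/C=C(\C)C(S(=O)(=O)c1ccccc1)C[C@@H]1C(C)(C)CC(=O)CC1(C)Cl
F2 | step 8 | (2E,6E)-9-[(1S,2S,5S)-5-{[diethoxy(methyl)silyl]oxy}-3,3-dimethylbicyclo[3.1.0]hexan-2-yl]-3,7-dimethyl-8-(phenylsulfonyl)nona-2,6-dien-1-yl acetate | CC(=O)OC/C=C(\C)CC/C=C(\C)C(S(=O)(=O)c1ccccc1)C[C@@H]1C(C)(C)C[C@@]2(O[Si](C)(OCC)OCC)C[C@@H]12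
F3 | step 10 | (2E,6E)-9-[(1R)-2-(hydroxymethyl)-2,5,5-trimethyl-3-oxocyclopentyl]-3,7-dimethyl-8-(phenylsulfonyl)nona-2,6-dien-1-yl acetate (mixture at the quaternary ring carbon and at C7) | CC(=O)OC/C=C(\C)CC/C=C(\C)C(S(=O)(=O)c1ccccc1)C[C@@H]1C(C)(C)CC(=O)C1(C)CO
F4 | step 10 | (2E,6E)-9-[(1R)-2-(iodomethyl)-2,5,5-trimethyl-3-oxocyclopentyl]-3,7-dimethyl-8-(phenylsulfonyl)nona-2,6-dien-1-yl acetate (mixture at the quaternary ring carbon and at C7) | CC(=O)OC/C=C(\C)CC/C=C(\C)C(S(=O)(=O)c1ccccc1)C[C@@H]1C(C)(C)CC(=O)C1(C)CI
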